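## Analysis of the target

Cyclointegrin is a tetracyclic flavone. Ring A carries a chelated 5-hydroxyl and a 7-methoxy group, the γ-pyranone carries ring B at C2, and an eight-membered dihydrooxocine bridges C3 and C2′ of ring B through the chain C9H2–C10H2–C11(CH3)2–O. There is no stereocentre. The oxocine twists ring B out of the chromone plane, but the twisted conformers should interconvert by ring inversion, so nothing stereochemical has to be set. The sensitive parts are the tertiary alkyl aryl ether at C11 (it can re-ionise in strong acid), the γ-pyranone (it ring-opens under hydroxide) and two electron-rich arenes that are easily alkylated, halogenated or oxidised. The difficulty lies in the medium ring with a fully substituted carbon on oxygen, in telling four phenolic oxygens apart (7-OMe, 5-OH, 4′-OH and the ring oxygen on C2′), and in fixing the orientation of the flavone. The plan rests on one feature: C9–C10–C11 with its two methyl groups is a prenyl group on C3 whose tertiary carbon is bonded to O-2′. That is the Markovnikov adduct of the 2′-hydroxyl across the C10=C11 bond of a 3-prenylflavone. C11–O is therefore the one oxocine bond that can be closed without reagent-derived atoms and without protecting groups.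

## Retrosynthetic reasoning

**C11–O (12 ⇒ 11).** The first cut is the C11–O bond of the oxocine. The other ring bonds are poorer choices: C3–C9 would need a metal-mediated C–C closure of a medium ring, C2′–O would need arylation of a tertiary alkoxide, and the bonds inside the chain have no functional handle. Opening C11–O turns 12 into its isomer 11, a 3-prenylflavone with free 5-, 2′- and 4′-hydroxyls. The forward reaction has to protonate C10, form the tertiary cation at C11 and let O-2′ alone capture it. The structure supports this:
- The 4′-hydroxyl cannot reach the side chain.
- The 5-hydroxyl is hydrogen-bonded to the C4 carbonyl and lies on the far side of that carbonyl from C9, too far for the C10–C11 tether to span.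
- The carbonyl oxygen can close only to a 4-alkoxybenzopyrylium ion, which falls apart again to the same cation.
- O-2′ is held cis to C9 across the C2=C3 bond, and the twist that the C3 substituent imposes on ring B lifts it towards C11.

The pyranone carbonyl is the most basic site of 11, so part of a catalytic acid charge will rest there. The acid loading is therefore set at 10–20 mol % and not at a trace. It is kept well below one equivalent so that the benzopyrylium trap cannot hold the material.

**O1–C2 and the acetals (11 ⇒ 10 ⇒ 9).** Compound 11 is traced to the open-chain 2-prenyl-1,3-diketone 9 by cutting the O1–C2 bond and putting methoxymethyl groups back on O-5, O-2′ and O-4′. One acidic operation does both in the forward direction. The free ring A phenol of 9 adds to the ring B ketone and water is lost to give the protected flavone 10; the acetals are then cleaved by the alcohol solvent. Acetal protection is chosen because it survives the three basic steps before it and needs neither hydrogen (which would saturate the prenyl group) nor a hard Lewis acid. The orientation of the flavone requires ring A to close before O-2′ is unmasked. Only the ring A phenol is free in 9, and its hemiketal is one dehydration away from 10, so this order is expected.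

**C3–C9 (9 ⇒ 7 + 8).** This cut separates prenyl bromide 8 from diketone 7. C3 lies between both carbonyl groups of 7 and is its most acidic carbon, so the bond can be made by enolate alkylation before the pyranone exists. Attaching the prenyl group to a finished flavone would need halogenation or metalation at C3 beside a very electron-rich ring A. The forward step must favour carbon over the enol oxygen and over the chelated ring A phenol, and must stop after one alkylation. A weak base in small excess and a near-stoichiometric charge of 8 are the handles.

**C2–C3 (7 ⇒ 6).** Diketone 7 is opened at the C2–C3 bond (flavone numbering) to aryl ester 6, the reverse of a Baker–Venkataraman acyl shift. The gain is regiochemical certainty. The ring A oxygen that carries the aroyl group in 6 is the one set free in 7 and later becomes O1. The other ortho oxygen of ring A stays protected and ends as the 5-hydroxyl.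

**Ester C–O (6 ⇒ 2 + 5).** Ester 6 divides at the acyl–oxygen bond into phenol 2 and acid 5. Activating 5 as an acyl chloride would release strong acid beside two acetals. The bond is therefore made with a carbodiimide and an acyl-transfer catalyst under neutral conditions.

**Protection (2 ⇒ 1; 5 ⇒ 4 ⇒ 3).** Phenol 2 comes from the symmetric diphenol 1 by protecting one of its two equivalent hydroxyls. After the first etherification the second is locked in a hydrogen bond to the ketone, which makes mono-protection workable. Acid 5 comes from ester 4 by saponification, and 4 from methyl ester 3 by protecting both hydroxyls. The ester is kept through the protection so that the carboxyl group is not alkylated.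

## Alternatives that were turned down

**Alternative 1:** The pyranone is cut at C3–C4 and O1–C2. This gives 2-(benzyloxy)-6-hydroxy-4-methoxybenzaldehyde A2 and the aryl alkyl alkyne 6-[2,4-bis(benzyloxy)phenyl]-2-methylhex-5-yn-2-ol A3. In the forward key step a trivalent rhodium catalyst such as [Cp*RhCl2]2, with Cu(OAc)2 as terminal oxidant, activates the aldehyde C–H with help from the phenoxide. The alkyne inserts and C–O bond formation closes the pyranone to give 5,2′,4′-tris(benzyloxy)-3-(3-hydroxy-3-methylbutyl)-7-methoxyflavone A1.
- For: the route is convergent. The usual insertion preference of aryl alkyl alkynes places the aryl group at C2. There is no C- versus O-alkylation question, and the saturated side chain allows robust benzyl ethers.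
- Against: the aldehyde of A2 is flanked by two ortho oxygens, so the C–H activation is hindered and decarbonylation can compete. A2 and A3 each need several steps. Most important, A1 is not cyclised. After hydrogenolysis its tertiary alcohol must still be ionised by acid and captured by O-2′, which is the same cation with the same selectivity questions and with water as an extra nucleophile.
- Comparison: Alternative 1 is stronger in convergence and in the certainty of the pyranone orientation. The chosen route offers cheaper classical steps and reaches the same cationic closure sooner, from the alkene that is the direct conjugate of that cation.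

**Alternative 2:** Ring A is cut at C4a–C5. This leaves the γ-pyranone β-keto ester A5, methyl 3-oxo-4-(pyranonyl)butanoate, in which the pyranone already carries the 4′-O-benzyl ring B and the oxocine. In the forward key step, strong base converts the C8 methylene into a vinylogous enolate. Its C4a terminus attacks the ester carbon, methanol is lost and the ring tautomerises to the resorcinol, giving 4′-O-benzyl-7-O-demethylcyclointegrin A4.
- For: ring A forms in one step with both oxygens in place, in the manner of a polyketide aromatisation. The oxocine would be made earlier, on a substrate without the ring A phenols. Hydrogenolysis is allowed.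
- Against: the oxocine problem is only moved to an earlier, less familiar substrate. The C6 methylene between ketone and ester is far more acidic than C8, so polyanion conditions are needed, and γ-pyranones open under strong bases. A4 still needs selective methylation at O-7 and debenzylation.
- Comparison: Alternative 2 is stronger in flexibility of the ring A pattern and in keeping electron-rich phenols away from the cationic step. The chosen route takes ring A with the correct oxygenation from a purchasable arene and is much shorter.

**Alternative 3:** The oxocine is cut at C3–C9. The precursor is the 3-iodoflavone A7, which carries 5- and 4′-benzyl ethers and a 2-methylbut-3-en-2-yl ether on O-2′. In the forward key step 9-BBN hydroborates the terminal alkene to the primary borane at C9. An intramolecular B-alkyl Suzuki–Miyaura coupling with the C3 iodide under zerovalent palladium (for example from PdCl2(dppf) with Cs2CO3) closes the ring to 5,4′-di-O-benzylcyclointegrin A6. Hydrogenolysis of A6 would give 12.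
- For: the tertiary C11–O bond is made early by intermolecular chemistry. The ring closure is an irreversible C–C bond formation with no carbocation, so the choice among oxygen nucleophiles never arises.
- Against: tertiary 1,1-dimethylallyl aryl ethers undergo aromatic Claisen rearrangement on warming and ionise in acid, yet the ether must survive the iodination and the heated coupling. Reductive elimination from a nine-membered palladacycle has to outrun β-hydride elimination and protodehalogenation. The iodide is flanked by the carbonyl and by an ortho-substituted aryl group. The step count is clearly higher.
- Comparison: Alternative 3 is stronger in irreversibility and regiochemical certainty of the ring closure. The chosen route offers brevity, no precious metal, and failure modes that are reversible and do not destroy material.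

Key step: step 8

Assumption: 2′,6′-dihydroxy-4′-methoxyacetophenone (1), methyl 2,4-dihydroxybenzoate (3) and prenyl bromide (8) are taken as purchasable compounds.

## Route

Step 1
Reactants: 1 2′,6′-dihydroxy-4′-methoxyacetophenone
Product: 2 1-[2-hydroxy-4-methoxy-6-(methoxymethoxy)phenyl]ethan-1-one
Conditions: MOMCl (1.1 equiv), iPr2NEt, CH2Cl2, 0 °C → rt
Reagents that add atoms: chloromethyl methyl ether (MOMCl), COCCl
Why: O-alkylation of a phenol with an α-chloro ether; the substrate is symmetric, and once one ether is formed the remaining hydroxyl is locked in a hydrogen bond to the ketone and is far less nucleophilic, so one equivalent of reagent should stop at the mono-ether.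

Step 2
Reactants: 3 methyl 2,4-dihydroxybenzoate
Product: 4 methyl 2,4-bis(methoxymethoxy)benzoate
Conditions: NaH (2.4 equiv), MOMCl (2.4 equiv), DMF, 0 °C → rt
Reagents that add atoms: chloromethyl methyl ether (MOMCl), COCCl
Why: Double O-alkylation of the sodium phenoxides; the hydride base is used because the 2-hydroxyl is chelated to the ester and reacts sluggishly with amine bases.

Step 3
Reactants: 4 methyl 2,4-bis(methoxymethoxy)benzoate
Product: 5 2,4-bis(methoxymethoxy)benzoic acid
Conditions: NaOH, MeOH/H2O, 60 °C; then 1 M HCl to pH 4, 0 °C
Reagents that add atoms: sodium hydroxide, [Na+].[OH-]
Why: Ester saponification by acyl–oxygen cleavage; aryl MOM acetals are inert to hydroxide, and the acid is set free by cold, careful acidification so that the acetals are not touched.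

Step 4
Reactants: 2 1-[2-hydroxy-4-methoxy-6-(methoxymethoxy)phenyl]ethan-1-one; 5 2,4-bis(methoxymethoxy)benzoic acid
Product: 6 2-acetyl-5-methoxy-3-(methoxymethoxy)phenyl 2,4-bis(methoxymethoxy)benzoate
Conditions: EDC·HCl, DMAP (cat.), CH2Cl2, rt
Reagents that add atoms: none
Why: Steglich esterification; the carbodiimide activates the acid without the strong acid that acyl chloride formation would release beside the acetals, and DMAP carries the acyl group to the chelated phenol.

Step 5
Reactants: 6 2-acetyl-5-methoxy-3-(methoxymethoxy)phenyl 2,4-bis(methoxymethoxy)benzoate
Product: 7 1-[2,4-bis(methoxymethoxy)phenyl]-3-[2-hydroxy-4-methoxy-6-(methoxymethoxy)phenyl]propane-1,3-dione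
Conditions: LiHMDS (2.5 equiv), THF, −78 °C → rt; AcOH
Reagents that add atoms: none
Why: Baker–Venkataraman rearrangement; the methyl ketone enolate attacks the neighbouring aryl ester through a six-membered transition state and the acyl group moves from oxygen to carbon. The second equivalent of base is taken up by the acidic diketone, which drives the transfer, and the non-nucleophilic amide base does not cleave the ester.

Step 6
Reactants: 7 1-[2,4-bis(methoxymethoxy)phenyl]-3-[2-hydroxy-4-methoxy-6-(methoxymethoxy)phenyl]propane-1,3-dione; 8 prenyl bromide (1-bromo-3-methylbut-2-ene, 1.05 equiv)
Product: 9 racemic 1-[2,4-bis(methoxymethoxy)phenyl]-3-[2-hydroxy-4-methoxy-6-(methoxymethoxy)phenyl]-2-(3-methylbut-2-en-1-yl)propane-1,3-dione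
Conditions: K2CO3 (1.2 equiv), acetone, 40 °C
Reagents that add atoms: none
Why: C-alkylation of a β-diketonate with an allylic bromide (SN2); the carbon between the carbonyls is expected to be the most acidic site, so a small excess of carbonate should leave the chelated phenol protonated, and potassium diketonates in acetone alkylate mainly at carbon. The new stereocentre is racemic and is destroyed in step 7.

Step 7
Reactants: 9 racemic 1-[2,4-bis(methoxymethoxy)phenyl]-3-[2-hydroxy-4-methoxy-6-(methoxymethoxy)phenyl]-2-(3-methylbut-2-en-1-yl)propane-1,3-dione
Product: 11 5,2′,4′-trihydroxy-7-methoxy-3-prenylflavone, via tris-MOM 3-prenylflavone 10 (not isolated)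
Conditions: HCl (ca. 1 M), MeOH, 40 °C
Reagents that add atoms: none
Why: Acid-catalysed cyclodehydration of an o-hydroxyaryl 1,3-diketone to the flavone, followed by methanolysis of the three MOM acetals. Only the ring A phenol is free at the outset and its hemiketal is one dehydration from the pyranone, so ring closure from ring A should precede loss of the ring B acetals, which fixes the orientation of the flavone. The acid is kept dilute and the temperature low so that the prenyl alkene is not attacked; any oxocine formed early is the target and is no loss.

Step 8
Reactants: 11 5,2′,4′-trihydroxy-7-methoxy-3-prenylflavone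
Product: 12 cyclointegrin
Conditions: TfOH (10–20 mol %), (CF3)2CHOH, 0.01 M, 25 → 40 °C
Reagents that add atoms: none
Why: The strong acid in the ionising, non-nucleophilic fluorinated alcohol protonates the trisubstituted alkene at C10 to give the tertiary cation at C11; the 2′-hydroxyl captures it and loses its proton, which forms the C11–O bond and returns the acid. The closest known reaction type is the Brønsted-acid-catalysed cyclisation of ortho-prenylphenols to 2,2-dimethylchromans, and the same hydroalkoxylation mechanism is used here for the eight-membered ether. The closure is formally 8-endo-trig with respect to C10=C11 but proceeds in practice as stepwise capture of a free tertiary cation, so orbital-alignment limits are relaxed; four of the eight ring atoms (C3, C2, C1′, C2′) are sp2 and cis-disposed, and the twist that the C3 substituent imposes on ring B brings O-2′ over C11. No stereocentre is formed because C11 carries two methyl groups. The step needs Markovnikov regioselectivity, which the tertiary over secondary cation secures, and selection of O-2′ among the oxygen nucleophiles: the 4′-hydroxyl is out of reach, the chelated 5-hydroxyl is separated from C9 by the C4 carbonyl so the two-carbon tether cannot span the gap, and the carbonyl oxygen gives only a 4-alkoxybenzopyrylium ion that re-ionises and cannot exceed the acid charge. The neutral aryl ether is the only closed-shell product that leaves the cation manifold other than the alkene isomers, which re-enter on protonation, so it should accumulate. High dilution suppresses intermolecular Friedel–Crafts alkylation of the electron-rich rings, and the acid loading allows for the fraction held at the basic pyranone carbonyl.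

## Compound list

1 | 2′,6′-dihydroxy-4′-methoxyacetophenone | CC(=O)c1c(O)cc(OC)cc1O | starting material
2 | 1-[2-hydroxy-4-methoxy-6-(methoxymethoxy)phenyl]ethan-1-one | CC(=O)c1c(O)cc(OC)cc1OCOC | intermediate
3 | methyl 2,4-dihydroxybenzoate | COC(=O)c1ccc(O)cc1O | starting material
4 | methyl 2,4-bis(methoxymethoxy)benzoate | COCOc1ccc(C(=O)OC)c(OCOC)c1 | intermediate
5 | 2,4-bis(methoxymethoxy)benzoic acid | COCOc1ccc(C(=O)O)c(OCOC)c1 | intermediate
6 | 2-acetyl-5-methoxy-3-(methoxymethoxy)phenyl 2,4-bis(methoxymethoxy)benzoate | CC(=O)c1c(OCOC)cc(OC)cc1OC(=O)c1ccc(OCOC)cc1OCOC | intermediate
7 | 1-[2,4-bis(methoxymethoxy)phenyl]-3-[2-hydroxy-4-methoxy-6-(methoxymethoxy)phenyl]propane-1,3-dione | COCOc1ccc(C(=O)CC(=O)c2c(O)cc(OC)cc2OCOC)c(OCOC)c1 | intermediate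
8 | prenyl bromide (1-bromo-3-methylbut-2-ene) | CC(C)=CCBr | starting material
9 | racemic 1-[2,4-bis(methoxymethoxy)phenyl]-3-[2-hydroxy-4-methoxy-6-(methoxymethoxy)phenyl]-2-(3-methylbut-2-en-1-yl)propane-1,3-dione | COCOc1ccc(C(=O)C(CC=C(C)C)C(=O)c2c(O)cc(OC)cc2OCOC)c(OCOC)c1 | intermediate
10 | 7-methoxy-5-(methoxymethoxy)-2-[2,4-bis(methoxymethoxy)phenyl]-3-(3-methylbut-2-en-1-yl)-4H-chromen-4-one (tris-MOM 3-prenylflavone) | COCOc1ccc(-c2oc3cc(OC)cc(OCOC)c3c(=O)c2CC=C(C)C)c(OCOC)c1 | intermediate
11 | 5-hydroxy-2-(2,4-dihydroxyphenyl)-7-methoxy-3-(3-methylbut-2-en-1-yl)-4H-chromen-4-one (5,2′,4′-trihydroxy-7-methoxy-3-prenylflavone) | COc1cc(O)c2c(=O)c(CC=C(C)C)c(-c3ccc(O)cc3O)oc2c1 | intermediate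
12 | cyclointegrin | COc1cc(O)c2c(=O)c3c(oc2c1)-c1ccc(O)cc1OC(C)(C)CC3 | target

## Step count and least certain steps

Total step count: 8. Longest linear sequence: 7 steps (steps 2 to 8, from 3 to 12).

**Step 8 (key step).** Ring closure is the slowest of the cation's options. The cation may be drained by intermolecular Friedel–Crafts alkylation of the electron-rich rings of a second molecule. It may also shuttle between the alkene isomers and the benzopyrylium trap while the acid rests on the pyranone carbonyl. The product ether can re-ionise if the acid is too strong or left too long. Fallback: from 11 directly to 12 by a radical–polar crossover hydroalkoxylation in place of protonation. The divalent cobalt salen complex N,N′-bis(3,5-di-tert-butylsalicylidene)-1,2-cyclohexanediaminocobalt, with PhSiH3 and N-fluoro-2,4,6-trimethylpyridinium triflate, transfers a hydrogen atom to C10. The tertiary radical is oxidised at cobalt and O-2′ displaces the metal. The closure is then Markovnikov by radical stability, irreversible and free of Brønsted acid, so neither ether re-ionisation nor acid sequestration applies. No compound outside the list is made (F0).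

**Step 6.** The anion of 7 is ambident and its carbon lies between two aroyl groups. Alkylation on oxygen (enol or ring A phenoxide) may therefore compete with alkylation on carbon, and a second alkylation of 9 may follow. Fallback: form the C3–C9 bond before the diketone exists. From 2, double deprotonation with LDA (phenoxide and ketone enolate) and alkylation of the enolate carbon with 8 should give 1-[2-hydroxy-4-methoxy-6-(methoxymethoxy)phenyl]-5-methylhex-4-en-1-one F1. Carbodiimide esterification of F1 with 5 gives 5-methoxy-3-(methoxymethoxy)-2-(5-methylhex-4-enoyl)phenyl 2,4-bis(methoxymethoxy)benzoate F2. Baker–Venkataraman rearrangement of F2 with LiHMDS returns to the route at 9.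

**Step 7.** Methanol or chloride may add across the prenyl alkene, or partial ring closures may occur, while the slower ring B acetals are being cleaved. The 2′-acetal may also be lost before the pyranone has closed, which would allow ring closure from the wrong phenol. Fallback: separate the two events and avoid protic acid. From 9, DBU in pyridine at 60 °C should dehydrate the hemiketal by an E1cB path to give 10, which is then isolated. ZnBr2 and propane-1-thiol in CH2Cl2 at 0 °C then cleave the three acetals by Lewis acid activation and thiol capture, returning to the route at 11. No compound outside the list is made (F0).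

**Step 5.** If the enolate attacks the electron-rich, ortho-substituted ester slowly, the aroyl group may be lost (return to 2) or transferred between molecules. Fallback: make the C2–C3 bond intermolecularly. From 2 and methyl ester 4, LiHMDS (3.5 equiv) in THF forms the dianion of 2, and its enolate carbon is acylated by 4 in a crossed Claisen condensation. This returns to the route at 7 and bypasses 5 and 6. No compound outside the list is made (F0).

## Further compounds

F0 | step 8 | none | none
F1 | step 6 | 1-[2-hydroxy-4-methoxy-6-(methoxymethoxy)phenyl]-5-methylhex-4-en-1-one | CC(C)=CCCC(=O)c1c(O)cc(OC)cc1OCOC
F2 | step 6 | 5-methoxy-3-(methoxymethoxy)-2-(5-methylhex-4-enoyl)phenyl 2,4-bis(methoxymethoxy)benzoate | CC(C)=CCCC(=O)c1c(OCOC)cc(OC)cc1OC(=O)c1ccc(OCOC)cc1OCOC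
F0 | step 7 | none | none
F0 | step 5 | none | none
A1 | alternative 1 | 5,2′,4′-tris(benzyloxy)-3-(3-hydroxy-3-methylbutyl)-7-methoxyflavone | COc1cc(OCc5ccccc5)c2c(=O)c(CCC(C)(C)O)c(-c3ccc(OCc4ccccc4)cc3OCc3ccccc3)oc2c1
A2 | alternative 1 | 2-(benzyloxy)-6-hydroxy-4-methoxybenzaldehyde | O=Cc1c(O)cc(OC)cc1OCc1ccccc1
A3 | alternative 1 | 6-[2,4-bis(benzyloxy)phenyl]-2-methylhex-5-yn-2-ol | CC(C)(O)CCC#Cc1ccc(OCc2ccccc2)cc1OCc1ccccc1
A4 | alternative 2 | 4′-O-benzyl-7-O-demethylcyclointegrin | Oc1cc(O)c2c(=O)c3c(oc2c1)-c1ccc(OCc4ccccc4)cc1OC(C)(C)CC3
A5 | alternative 2 | methyl 3-oxo-4-(pyranonyl)butanoate carrying the 4′-O-benzyl ring B and the oxocine (ring A seco precursor) | COC(=O)CC(=O)Cc1cc(=O)c2c(o1)-c1ccc(OCc3ccccc3)cc1OC(C)(C)CC2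
A6 | alternative 3 | 5,4′-di-O-benzylcyclointegrin | COc1cc(OCc4ccccc4)c2c(=O)c3c(oc2c1)-c1ccc(OCc5ccccc5)cc1OC(C)(C)CC3
A7 | alternative 3 | 5-(benzyloxy)-2-[4-(benzyloxy)-2-(2-methylbut-3-en-2-yloxy)phenyl]-3-iodo-7-methoxy-4H-chromen-4-one | COc1cc(OCc2ccccc2)c2c(=O)c(I)c(-c3ccc(OCc4ccccc4)cc3OC(C)(C)C=C)oc2c1
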